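## Analysis of the target

Target 32 is a heptacyclic dimer of two guaianolide halves. The unprimed half holds ring A (cyclopentanone C1–C5), ring B (cycloheptene C1, C10, C9, C8, C7, C6, C5) and lactone ring C. The primed half holds cyclopentanone ring E, cycloheptane ring F and lactone ring G. Cyclohexene ring D (C2–C1=C10–C14–C15'–C4') joins them and is spiro at C4'.

There are nine stereocentres. C1', C5', C6' and C7' are those of natural dehydrocostus lactone (cis ring fusion with 1α,5α-H, trans lactone with 6β-H and 7α-H), and C5, C6 and C7 repeat that pattern. The tertiary alcohol C2 (OH α, cis to H-5) sits next to the quaternary spiro carbon C4', which is bonded to C2 on the α face of ring E; C2–O and C3' are trans across ring D.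

The sensitive groups are three exocyclic Michael acceptors (the C4=C15 enone and two α-methylene lactones), the α-ketol C2–OH/C3=O, the β-hydroxy ketone C2–OH/C3'=O (retro-aldol) and the 1,1-disubstituted C10'=C14' alkene.

Two things make the synthesis hard. The first is the congested C2/C4' pair. The second is a twin problem: the C3 and C3' cyclopentanones each have one α-methylene (C4 and C2'), and there are two lactones, so any late methylenation has to tell twins apart.

The strategy rests on the tetrasubstituted C1=C10 alkene shared by rings A, B and D. It is read as the two carbons of an alkyne, and the C6–C7 unit with its oxygen at C6 is read as the silyl enol ether of a cyclopropyl ketone. Rings A and B then come from one rhodium-catalysed (5+2) cycloaddition.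

## Retrosynthetic reasoning

**32 ⇒ 31 (C3' oxidation level).** The C3' ketone is taken back to a secondary alcohol. While it is an alcohol there is no β-hydroxy ketone to undergo retro-aldol cleavage and no enolisable C2' methylene to compete with C4. The last forward step only has to oxidise one hindered secondary alcohol next to a tertiary one.

**31 ⇒ 29 ⇒ 27 (C4–C15 and C11–C13).** Both exocyclic methylene carbons are removed together. In 27 the only enolisable carbonyl groups are the C3 ketone (toward C4 only, C2 being quaternary) and the unprimed lactone (C11). One soft-enolisation and aminomethylation sequence followed by quaternisation and elimination installs both alkenes without a strong base, which the primed α-methylene lactone would not tolerate.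

**27 ⇒ 26 ⇒ 24 (C3 ketal, lactone C–O bond, C6–H).** The C3 ketone is masked as its dimethyl ketal until after all hydride chemistry. The lactone is opened to the C6 ketone and C12 methyl ester of 24. One borohydride step must reduce C6 from the β face, after which the 6α-alkoxide closes ring C, and must also reduce C3', which supplies the C3' mask used above.

**24 ⇒ 23 (C7–H).** The C6 ketone is the hydrolysis product of the C6=C7 silyl enol ether. Protonation at C7 has to place the side chain β, cis-1,3 to C4, which is both the kinetic and the thermodynamic preference.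

**23 ⇒ 22 (C2–C4', ring D).** Cutting the bond between the tertiary carbinol and the spiro carbon reveals an aldol. The nucleophile is the C3'=C4' silyl enol ether and the electrophile is the C2 ketone. Only the six-membered closure is geometrically possible, and the step creates C2 and C4' together.

**22 ⇒ 21 (C1–C5 and C9–C10, rings A and B).** This is the key disconnection. It is made here because it turns the whole bicyclic unprimed core into a linear chain in which the alkyne carbons are C1 and C10 and a 1,1-disubstituted cyclopropane supplies C7, C8 and C9. The forward step has to create only one stereocentre, C5.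

**21 ⇒ 20 ⇒ 18 + 8 (enol ether; C1–C2).** The (Z)-enol ether comes from ketone 20, which can enolise in one direction only. The ynone is cut at the acyl–alkyne bond into acid 18 and terminal alkyne 8, a mild union that tolerates every group present.

**8 ⇒ 7 ⇒ 3 + 4 (C14–C15').** The butynyl chain on C4' and the regiodefined C3' enol ether arise together from conjugate addition of a propargyl unit from 4 to the exocyclic enone of 3, with the enolate trapped on oxygen. Enone 3 comes in two oxidations from commercial lactone 1, which brings all four primed stereocentres and the primed α-methylene lactone.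

**18 ⇒ 17 ⇒ 15 ⇒ 12 + 13 (C4–C5; C3 oxidation).** The α-keto acid is masked as a 2-methylidene ester. The C4–C5 bond is made by alkylating the methyl ketone enolate of 12 with allylic bromide 13, ozonolysis unveils the C3 ketone, and the tert-butyl/methyl ester pair distinguishes C2 from C12.

**12 ⇒ 11 ⇒ 9 (cyclopropane; C5–C6).** The cyclopropane is made by methylene transfer to the 2-methylidene ketone 11. Ketone 11 comes from acylation of a methyl organometallic by the acid chloride of monoester 9, whose two carboxyl groups are already differentiated.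

## Alternatives that were turned down

**Alternative 1:** Ring B is cut at C9–C10 and C5–C6. In the forward step a chiral dirhodium tetracarboxylate turns vinyl diazo ester A2 into a carbenoid at C10, which cyclopropanates the terminal alkene of silyloxy diene A3; the cis-divinylcyclopropane then undergoes Cope rearrangement to hydroazulene A1.

- For it: this catalytic asymmetric (4+3) is reliable, starts from two small achiral pieces, and sets C5 and the C6 oxygen stereocentre together. On that point it is stronger than the chosen route, which sets C5 by catalyst and C6 later by substrate-controlled hydride delivery.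
- Against it: A1 has no C3 oxygen, carries a C7=C8 alkene that must be reduced with control at C7, and contains nothing of the primed half. Joining it to the primed half needs a C14 nucleophile or electrophile made from the ester, a second bond (C2–C4') and an oxidation at unactivated C3.
- Comparison: the chosen route accepts weaker control at C6 in exchange for early convergence. Both halves are joined by a mild acylation before the key step, C3 is oxidised from the start, and the adduct already has every carbon of rings A, B and D in place.

**Alternative 2:** Ring A is cut at C2–C3. In the forward step a triazolium-derived carbene turns a C3 aldehyde into an acyl anion equivalent that adds to the C2 ketone of the ring D enone, giving ketol A4.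

- For it: the α-ketol, the most delicate motif, is made directly and late in one intramolecular crossed benzoin reaction. This is more direct than the chosen route, which makes the carbinol by an aldol and unmasks the C3 ketone from a ketal.
- Against it: the substrate of that step is nearly the whole molecule. Rings B to G, the spiro centre and an epimerisable C4 stereocentre must already exist, so the hard bonds of rings B and D are not addressed. The ketone is flanked by the spiro quaternary carbon, so addition is hindered and reversible. A4 still needs three methylene groups unveiled, two of them from 11-methyl lactones by strong-base selenation in the presence of the retro-aldol-prone hydroxy ketone.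
- Comparison: the chosen route is shorter overall because its key step builds two rings, and it uses the natural primed lactone with its methylene intact.

**Alternative 3:** Ring D is cut at C14–C15' and ring E at the migrating C5' bond. In the forward step a Lewis acid ionises a C14 allylic acetate, the C4'=C15' alkene attacks through C15', and a cyclobutanol expands by 1,2-shift to give A5.

- For it: one cascade makes ring D, ring E and the quaternary C4' without an aldol equilibrium. For the spiro centre it is more elegant than the chosen aldol.
- Against it: the allyl cation is delocalised over C14 and C1, so capture at C1 or elimination competes. It must be generated next to an enone and an α-methylene lactone. The primed half has to be rebuilt as a cyclobutanol with a 10'-ketone, so the chiral-pool lactone cannot be used. The 10'-ketone must later be methylenated in the presence of the C3 and C3' ketones.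
- Comparison: the chosen route keeps the natural primed half untouched from commercial 1 and places its main risk in one well-studied cycloaddition class.

Key step: step 12

Assumptions (remarks on the chemistry): 1, 4, 9 and 13 are bought; the BINAP enantiomer that gives the C5 configuration drawn is assigned by a test reaction; centres that are erased later (C3' carbinol in 26–31, C4 and C11 in 29 and 30) are carried as mixtures.

## Route

**Step 1**
Reactants: 1 (−)-dehydrocostus lactone
Product: 2 3-epizaluzanin C (3'α-hydroxy)
Conditions: SeO2 (0.3 equiv), t-BuOOH, CH2Cl2, 0 °C → rt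
Reagents that add atoms: tert-butyl hydroperoxide, CC(C)(C)OO
Why: Allylic oxidation by SeO2 (ene reaction, then [2,3]-shift) with the hydroperoxide as terminal oxidant should hydroxylate the ring methylene C3' next to the C4'=C15' alkene from the open α face; the C3' configuration is erased in step 2.

**Step 2**
Reactants: 2 3-epizaluzanin C
Product: 3 dehydrozaluzanin C
Conditions: DMP, NaHCO3, CH2Cl2, 0 °C → rt
Reagents that add atoms: none
Why: Buffered Dess–Martin oxidation of the allylic alcohol should give the exocyclic enone without touching the α-methylene lactone; 3 is used at once because such enones dimerise on standing.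

**Step 3**
Reactants: 3 dehydrozaluzanin C; 4 1-(trimethylsilyl)propyne
Product: 7 C3' O-TIPS enol ether carrying a 4-(trimethylsilyl)but-3-ynyl chain on C4', via lithium bis[3-(trimethylsilyl)prop-2-yn-1-yl]cuprate 5 (not isolated), via C3' lithium enolate 6 (not isolated)
Conditions: 4, n-BuLi, THF, −78 → −20 °C; CuBr·SMe2 (0.5 equiv per Li), −78 °C; then 3, −78 °C; then TIPSOTf, −78 → −30 °C
Reagents that add atoms: triisopropylsilyl triflate, CC(C)[Si](OS(=O)(=O)C(F)(F)F)(C(C)C)C(C)C
Why: Conjugate addition of a Gilman-type cuprate to the s-cis exocyclic enone followed by O-silylation of the enolate; the soft cuprate should prefer the enone to the lactone acceptor at −78 °C, the C-silyl group steers transfer through the propargylic CH2, and trapping fixes the tetrasubstituted C3'=C4' enol ether that enolisation of the ketone would not guarantee. No stereocentre is formed.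

**Step 4**
Reactants: 7 C-silylated alkyne
Product: 8 C3' O-TIPS enol ether carrying a but-3-ynyl chain on C4'
Conditions: AgOTf (10 mol%), CH2Cl2/MeOH/H2O, rt
Reagents that add atoms: none
Why: Silver-catalysed protodesilylation of the C(sp)–SiMe3 bond runs through a silver acetylide in neutral medium, so the bulky O-silyl enol ether and the α-methylene lactone (which carbonate in methanol would attack) should be left alone.

**Step 5**
Reactants: 9 itaconic acid 4-methyl ester
Product: 11 methyl 3-methylidene-4-oxopentanoate, via methyl 3-(chlorocarbonyl)but-3-enoate 10 (not isolated)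
Conditions: (COCl)2, DMF (cat.), CH2Cl2, 0 °C → rt; then MeZnCl, Pd(PPh3)4 (3 mol%), THF, 0 °C
Reagents that add atoms: oxalyl chloride, ClC(=O)C(=O)Cl (chlorine of 10 only); methylzinc chloride, C[Zn]Cl
Why: Negishi acylation: the acyl–palladium species takes the methyl group from zinc faster than the organozinc adds to the ester or the alkene, and the neutral conditions should keep the alkene from moving into conjugation with the ester. The methyl group becomes C5.

**Step 6**
Reactants: 11 methyl 3-methylidene-4-oxopentanoate
Product: 12 methyl 2-(1-acetylcyclopropyl)acetate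
Conditions: CH2N2, Pd(OAc)2 (2 mol%), Et2O, 0 °C
Reagents that add atoms: diazomethane, C=[N+]=[N-]
Why: Palladium-catalysed methylene transfer cyclopropanates terminal electron-poor alkenes under neutral conditions, so the acidic CH2 between alkene and ester is not deprotonated as it could be by a sulfoxonium ylide.

**Step 7**
Reactants: 12 methyl 2-(1-acetylcyclopropyl)acetate; 13 tert-butyl 2-(bromomethyl)prop-2-enoate
Product: 15 tert-butyl 5-[1-(2-methoxy-2-oxoethyl)cyclopropyl]-2-methylidene-5-oxopentanoate, via lithium enolate of the methyl ketone 14 (not isolated)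
Conditions: LDA, THF, −78 °C; then 13, −78 °C
Reagents that add atoms: none
Why: Kinetic enolisation takes the methyl ketone proton (the other α-carbon is quaternary and the ester CH2 is less acidic and neopentyl), and the enolate displaces bromide from the very reactive allylic bromide (SN2 or SN2', same product) before Claisen-type side reactions set in. This forms C4–C5.

**Step 8**
Reactants: 15 2-methylidene ester
Product: 17 tert-butyl 2,2-dimethoxy-5-[1-(2-methoxy-2-oxoethyl)cyclopropyl]-5-oxopentanoate, via tert-butyl 2,5-dioxo ester 16 (not isolated)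
Conditions: O3, CH2Cl2, −78 °C; Me2S; then HC(OMe)3, p-TsOH (cat.), MeOH, rt
Reagents that add atoms: ozone, [O-][O+]=O; trimethyl orthoformate, COC(OC)OC
Why: Ozonolysis of the only alkene gives the α-keto ester, whose very electrophilic ketone should be ketalised selectively while the hindered, cyclopropane-conjugated C6 ketone is not.

**Step 9**
Reactants: 17 ketal tert-butyl ester
Product: 18 2,2-dimethoxy-5-[1-(2-methoxy-2-oxoethyl)cyclopropyl]-5-oxopentanoic acid
Conditions: CF3CO2H, CH2Cl2, 0 °C → rt
Reagents that add atoms: none
Why: Anhydrous acidolysis of the tert-butyl ester (loss of isobutene) should spare the methyl ester and the ketal, whose ionisation is disfavoured by the adjacent carboxyl group.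

**Step 10**
Reactants: 18 ketal acid; 8 terminal alkyne
Product: 20 ynone with C2 ketone between the C1≡C10 alkyne and the C3 ketal, via acid chloride 19 (not isolated)
Conditions: 18, 1-chloro-N,N,2-trimethylprop-1-en-1-amine, CH2Cl2, 0 °C; then 8, PdCl2(PPh3)2 (2 mol%), CuI (4 mol%), Et3N, THF, rt
Reagents that add atoms: 1-chloro-N,N,2-trimethylprop-1-en-1-amine, CC(C)=C(Cl)N(C)C (chlorine of 19 only)
Why: Neutral chlorination gives an acid chloride with no α-hydrogen (no ketene), which couples with the terminal alkyne in an acyl Sonogashira reaction at room temperature; lactone, ester, ketone, ketal and the TIPS enol ether tolerate the amine base.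

**Step 11**
Reactants: 20 ynone ketone
Product: 21 (Z)-C6 O-TBS enol ether (yne-vinylcyclopropane)
Conditions: TBSOTf, Et3N, CH2Cl2, −78 → −20 °C
Reagents that add atoms: tert-butyldimethylsilyl triflate, CC(C)(C)[Si](C)(C)OS(=O)(=O)C(F)(F)F
Why: Soft enolisation of the cyclopropyl ketone can only go toward C5 because C7 is quaternary. The Z isomer is expected because the E isomer would press the C4 chain against the quaternary cyclopropane. The ynone has no α-hydrogen and the C3' ketone is already masked.

**Step 12 (key step)**
Reactants: 21 (Z)-C6 O-TBS enol ether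
Product: 22 (5+2) adduct with rings A and B closed (5α-H, C2 ketone, C6=C7 O-TBS enol ether)
Conditions: [Rh(BINAP)]SbF6 (10 mol%; ligand enantiomer chosen for 5S), ClCH2CH2Cl, 60 °C
Reagents that add atoms: none
Why: This is the known rhodium-catalysed intramolecular (5+2) cycloaddition of an alkyne with a 1-siloxy-vinylcyclopropane. The cationic monovalent rhodium complex binds the C5=C6 enol ether and cleaves the cyclopropane bond C7–C9, giving a trivalent rhodium metallacycle bonded to C9 and to the C5–C6–C7 allyl unit; the tethered alkyne inserts at C5 (C1–C5 formed) and reductive elimination joins C9 to C10. Ring A closes as a five-membered ring because the three-atom tether C2–C3–C4 links C1 to C5 (exo with respect to the tether), and ring B closes as the seven-membered ring by the C9–C10 reductive elimination from the eight-membered rhodacycle. C5 is the only new stereocentre; it is set by the face of the enol ether that the C2-symmetric BINAP pocket offers, since the primed stereocentres are too remote to interfere. There is no regiochemical question because C8 and C9 are equivalent methylenes, and the alkyne carbons end as the C1=C10 alkene. Chemoselectivity rests on the tether: only the ynone alkyne can reach the metallacycle, while the TIPS enol ether, the exocyclic alkenes and the lactone acceptor are remote or fully substituted. The Z geometry keeps the tether trans to the cyclopropane so the s-cis conformer needed for cyclometallation is accessible, and the siloxy group speeds ring cleavage. A non-coordinating counter-ion and a non-basic solvent should keep the doubly allylic C5–H from isomerising.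

**Step 13**
Reactants: 22 (5+2) adduct
Product: 23 ring D aldol product (C2 tertiary alcohol, C4' spiro centre, C3' ketone)
Conditions: TiCl4, CH2Cl2, −78 °C; aq. NaHCO3
Reagents that add atoms: none
Why: Intramolecular Mukaiyama aldol; only the six-membered closure C4'→C2 is possible (attack at C10 would give a four-membered ring). C4' should be attacked on the convex α face of the cis-fused ring E/F bicycle (syn to H-5'). An open antiperiplanar transition state puts the titanium-bound C2 oxygen anti to C3', which in the nascent cyclohexene is the trans O/C3' relation of the target.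

**Step 14**
Reactants: 23 aldol product
Product: 24 C6 ketone (7α-H)
Conditions: HF·pyridine, pyridine, THF, 0 °C
Reagents that add atoms: none
Why: Cleavage of the TBS enol ether with protonation at C7; kinetic approach opposite to C4 on C5 and the thermodynamic preference for a side chain cis-1,3 to C4 both favour 7α-H. The non-basic medium should keep C5 (now α to a ketone and allylic) and the β-hydroxy ketone intact.

**Step 15**
Reactants: 24 C6 ketone
Product: 26 trans-lactone (ring C closed) with C3' carbinol and C3 ketal, via 6α-hydroxy methyl ester 25 (not isolated)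
Conditions: NaBH4, CeCl3·7H2O, MeOH/THF, −78 → 0 °C; then PPTS (cat.), CH2Cl2, rt
Reagents that add atoms: none
Why: Luche reduction; the small hydride should attack C6 anti to the axial 5α- and 7α-hydrogens (axial attack), giving the all-equatorial 6α-alkoxide that closes onto the C12 ester as the trans lactone. The C3' ketone is reduced on purpose, which removes the retro-aldol pathway and the C2' enolisation site for steps 16–18. The lactones and the ketal are inert, and cerium suppresses conjugate reduction of the primed lactone.

**Step 16**
Reactants: 26 ketal lactone diol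
Product: 27 C3 ketone (α-ketol) lactone diol
Conditions: 1 M HCl, THF, rt
Reagents that add atoms: water, O
Why: Hydrolysis of the dimethyl ketal through the C3 oxocarbenium ion; ionisation of the tertiary allylic C2–OH is disfavoured by the neighbouring oxygenated carbons, and dilute acid at room temperature should leave the exocyclic alkenes in place.

**Step 17**
Reactants: 27 α-ketol lactone diol
Product: 29 bis-Mannich base (Me2NCH2 on C4 and on C11), via tetrakis(trimethylsilyl) derivative 28 (not isolated)
Conditions: TMSOTf, i-Pr2NEt, CH2Cl2, 0 °C → rt; then Me2N=CH2 I, CH2Cl2, rt; then 1 M HCl, THF; NaHCO3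
Reagents that add atoms: trimethylsilyl triflate, C[Si](C)(C)OS(=O)(=O)C(F)(F)F (silyl groups of 28 only); dimethyl(methylidene)ammonium iodide, C=[N+](C)C.[I-]
Why: Soft enolisation turns the only two enolisable carbonyl groups into nucleophiles (C3 ketone → C3=C4 silyl enol ether, unprimed lactone → silyl ketene acetal) and silylates both hydroxyls; both then undergo Mannich reaction with the iminium salt. The hindered amine does not add to the primed α-methylene lactone, and no strong base is used.

**Step 18**
Reactants: 29 bis-Mannich base
Product: 31 3'-hydroxy precursor with C4=C15 and C11=C13 in place, via bis(trimethylammonium) diiodide 30 (not isolated)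
Conditions: MeI, MeCN, rt; then aq. NaHCO3, EtOAc, rt
Reagents that add atoms: iodomethane, CI (N-methyl groups of 30 only)
Why: Quaternisation and E1cB elimination of trimethylamine from the β-ammonium ketone and the β-ammonium lactone should unveil both exocyclic alkenes at once under bicarbonate.

**Step 19**
Reactants: 31 3'-hydroxy precursor
Product: 32 target
Conditions: DMP, NaHCO3, CH2Cl2, 0 °C → rt
Reagents that add atoms: none
Why: Dess–Martin oxidation of the single secondary alcohol gives the C3' ketone; the tertiary C2–OH cannot be oxidised and the buffered medium should not trigger retro-aldol cleavage or harm the three Michael acceptors.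

## Compound list

1 | (−)-dehydrocostus lactone (guaia-4(15),10(14),11(13)-trien-12,6α-olide; 1α,5α,7α-H, 6β-H) | C=C1CC[C@H]2C(=C)CC[C@H]3C(=C)C(=O)O[C@@H]3[C@@H]12 | starting material
2 | 3-epizaluzanin C (3'α-hydroxy derivative of 1) | C=C1[C@H](O)C[C@H]2C(=C)CC[C@H]3C(=C)C(=O)O[C@@H]3[C@@H]12 | intermediate
3 | dehydrozaluzanin C (3'-oxo derivative of 1) | C=C1C(=O)C[C@H]2C(=C)CC[C@H]3C(=C)C(=O)O[C@@H]3[C@@H]12 | intermediate
4 | 1-(trimethylsilyl)propyne | CC#C[Si](C)(C)C | starting material
5 | lithium bis[3-(trimethylsilyl)prop-2-yn-1-yl]cuprate | [Li+].C[Si](C)(C)C#CC[Cu-]CC#C[Si](C)(C)C | intermediate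
6 | C3' lithium enolate (C3'=C4') of the conjugate adduct of 3 | C[Si](C)(C)C#CCCC1=C(O[Li])C[C@H]2C(=C)CC[C@H]3C(=C)C(=O)O[C@@H]3[C@@H]12 | intermediate
7 | primed unit as C3' O-TIPS enol ether (C3'=C4') with a 4-(trimethylsilyl)but-3-ynyl chain (C15', C14, C10, C1) on C4' | C[Si](C)(C)C#CCCC1=C(O[Si](C(C)C)(C(C)C)C(C)C)C[C@H]2C(=C)CC[C@H]3C(=C)C(=O)O[C@@H]3[C@@H]12 | intermediate
8 | primed unit as C3' O-TIPS enol ether with a but-3-ynyl chain on C4' (terminal alkyne) | C#CCCC1=C(O[Si](C(C)C)(C(C)C)C(C)C)C[C@H]2C(=C)CC[C@H]3C(=C)C(=O)O[C@@H]3[C@@H]12 | intermediate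
9 | itaconic acid 4-methyl ester (4-methoxy-2-methylidene-4-oxobutanoic acid) | C=C(CC(=O)OC)C(=O)O | starting material
10 | methyl 3-(chlorocarbonyl)but-3-enoate | C=C(CC(=O)OC)C(=O)Cl | intermediate
11 | methyl 3-methylidene-4-oxopentanoate | CC(=O)C(=C)CC(=O)OC | intermediate
12 | methyl 2-(1-acetylcyclopropyl)acetate | CC(=O)C1(CC(=O)OC)CC1 | intermediate
13 | tert-butyl 2-(bromomethyl)prop-2-enoate | C=C(CBr)C(=O)OC(C)(C)C | starting material
14 | lithium enolate of methyl ketone 12 | [Li]OC(=C)C1(CC(=O)OC)CC1 | intermediate
15 | tert-butyl 5-[1-(2-methoxy-2-oxoethyl)cyclopropyl]-2-methylidene-5-oxopentanoate | CC(C)(C)OC(=O)C(=C)CCC(=O)C1(CC(=O)OC)CC1 | intermediate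
16 | tert-butyl 5-[1-(2-methoxy-2-oxoethyl)cyclopropyl]-2,5-dioxopentanoate | CC(C)(C)OC(=O)C(=O)CCC(=O)C1(CC(=O)OC)CC1 | intermediate
17 | tert-butyl 2,2-dimethoxy-5-[1-(2-methoxy-2-oxoethyl)cyclopropyl]-5-oxopentanoate | CC(C)(C)OC(=O)C(OC)(OC)CCC(=O)C1(CC(=O)OC)CC1 | intermediate
18 | 2,2-dimethoxy-5-[1-(2-methoxy-2-oxoethyl)cyclopropyl]-5-oxopentanoic acid (C2 acid, C3 ketal, C6 ketone, C12 ester) | OC(=O)C(OC)(OC)CCC(=O)C1(CC(=O)OC)CC1 | intermediate
19 | acid chloride of 18 | ClC(=O)C(OC)(OC)CCC(=O)C1(CC(=O)OC)CC1 | intermediate
20 | ynone: C2 ketone between the C1≡C10 alkyne and the C3 dimethyl ketal, C6 cyclopropyl ketone, C12 methyl ester, primed unit as C3' O-TIPS enol ether | COC(=O)CC1(CC1)C(=O)CCC(OC)(OC)C(=O)C#CCCC2=C(O[Si](C(C)C)(C(C)C)C(C)C)C[C@H]3C(=C)CC[C@H]4C(=C)C(=O)O[C@@H]4[C@@H]23 | intermediate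
21 | cycloaddition precursor: (Z)-C6 O-TBS enol ether (C5=C6) of 20 | COC(=O)CC1(CC1)/C(O[Si](C)(C)C(C)(C)C)=C/CC(OC)(OC)C(=O)C#CCCC2=C(O[Si](C(C)C)(C(C)C)C(C)C)C[C@H]3C(=C)CC[C@H]4C(=C)C(=O)O[C@@H]4[C@@H]23 | intermediate
22 | (5+2) adduct: rings A and B closed, 5α-H, C1=C10, C2 ketone, C3 dimethyl ketal, C6=C7 O-TBS enol ether, C7 CH2CO2Me; C10 linked by C14–C15' to C4' of the C3' O-TIPS enol ether | C1C(OC)(OC)C(=O)C3=C(CCC(CC(=O)OC)=C(O[Si](C)(C)C(C)(C)C)[C@@H]13)CCC1=C(O[Si](C(C)C)(C(C)C)C(C)C)C[C@H]2C(=C)CC[C@H]3C(=C)C(=O)O[C@@H]3[C@@H]12 | intermediate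
23 | aldol product: ring D closed, C2 tertiary alcohol (α-OH), C4' spiro centre, C3' ketone, C6=C7 O-TBS enol ether retained | C1C(OC)(OC)[C@]2(O)C3=C(CCC(CC(=O)OC)=C(O[Si](C)(C)C(C)(C)C)[C@@H]13)CC[C@]21C(=O)C[C@H]2C(=C)CC[C@H]3C(=C)C(=O)O[C@@H]3[C@H]21 | intermediate
24 | C6 ketone with 7α-H (side chain β), C2 alcohol, C3 ketal, C3' ketone | C1C(OC)(OC)[C@]2(O)C3=C(CC[C@@H](CC(=O)OC)C(=O)[C@@H]13)CC[C@]21C(=O)C[C@H]2C(=C)CC[C@H]3C(=C)C(=O)O[C@@H]3[C@H]21 | intermediate
25 | 6α-hydroxy methyl ester with C3' carbinol (C3' configuration not controlled) | C1C(OC)(OC)[C@]2(O)C3=C(CC[C@@H](CC(=O)OC)[C@H](O)[C@@H]13)CC[C@]21C(O)C[C@H]2C(=C)CC[C@H]3C(=C)C(=O)O[C@@H]3[C@H]21 | intermediate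
26 | trans-lactone (ring C, 6β-H, 7α-H, C11 H2), C2 alcohol, C3 dimethyl ketal, C3' carbinol | C1C(OC)(OC)[C@]2(O)C3=C(CC[C@H]4CC(=O)O[C@@H]4[C@@H]13)CC[C@]21C(O)C[C@H]2C(=C)CC[C@H]3C(=C)C(=O)O[C@@H]3[C@H]21 | intermediate
27 | α-ketol: C3 ketone, C2 alcohol, ring C lactone (C11 H2), C3' carbinol | C1C(=O)[C@]2(O)C3=C(CC[C@H]4CC(=O)O[C@@H]4[C@@H]13)CC[C@]21C(O)C[C@H]2C(=C)CC[C@H]3C(=C)C(=O)O[C@@H]3[C@H]21 | intermediate
28 | tetrakis(trimethylsilyl) derivative of 27: C3=C4 silyl enol ether, C11=C12 silyl ketene acetal, C2 and C3' O-silyl ethers | C1=C(O[Si](C)(C)C)[C@]2(O[Si](C)(C)C)C3=C(CC[C@H]4C=C(O[Si](C)(C)C)O[C@@H]4[C@@H]13)CC[C@]21C(O[Si](C)(C)C)C[C@H]2C(=C)CC[C@H]3C(=C)C(=O)O[C@@H]3[C@H]21 | intermediate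
29 | bis-Mannich base: dimethylaminomethyl groups on C4 and on C11 (both centres as mixtures) | CN(C)CC1C(=O)[C@]2(O)C3=C(CC[C@H]4C(CN(C)C)C(=O)O[C@@H]4[C@@H]13)CC[C@]21C(O)C[C@H]2C(=C)CC[C@H]3C(=C)C(=O)O[C@@H]3[C@H]21 | intermediate
30 | bis(trimethylammonium) diiodide of 29 | C[N+](C)(C)CC1C(=O)[C@]2(O)C3=C(CC[C@H]4C(C[N+](C)(C)C)C(=O)O[C@@H]4[C@@H]13)CC[C@]21C(O)C[C@H]2C(=C)CC[C@H]3C(=C)C(=O)O[C@@H]3[C@H]21.[I-].[I-] | intermediate
31 | 3'-hydroxy precursor: target skeleton with C4=C15 and C11=C13 in place and C3' carbinol instead of ketone | C=C1C(=O)[C@]2(O)C3=C(CC[C@H]4C(=C)C(=O)O[C@@H]4[C@@H]13)CC[C@]21C(O)C[C@H]2C(=C)CC[C@H]3C(=C)C(=O)O[C@@H]3[C@H]21 | intermediate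
32 | CNP0269880.2 | C=C1C(=O)[C@]2(O)C3=C(CC[C@H]4C(=C)C(=O)O[C@@H]4[C@@H]13)CC[C@]21C(=O)C[C@H]2C(=C)CC[C@H]3C(=C)C(=O)O[C@@H]3[C@H]21 | target

## Step count and risk

Total step count: 19. Longest linear sequence: 15 steps (9 → 32, steps 5–19); the branch from 1 contributes 4 steps before the union in step 10.

**Step 12 (key step).** The cationic rhodium centre may be held by the ynone carbonyl and ketal oxygens, so that cyclometallation of the hindered, fully substituted vinylcyclopropane becomes slow; the facial choice at C5, which only the ligand controls, then erodes, and the longer heating invites migration of the C1=C10 alkene. The fallback sets out from 21: asymmetric transfer hydrogenation of the ynone carbonyl (RuCl(p-cymene)(TsDPEN), i-PrOH; the catalyst enantiomer that delivers the C2 epimer needed for 5S) gives the C2 propargylic alcohol F1, which no longer has a conjugated carbonyl on the alkyne. Cycloaddition of F1 with neutral [Rh(CO)2Cl]2 in ClCH2CH2Cl gives the bicyclic allylic alcohol F2, the carbinol stereocentre in the tether taking over control at C5 from the ligand. Oxidation of F2 with MnO2 comes back to 22.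

**Step 3.** The ambident ligand may be transferred through its silyl-bearing terminus (giving an allenylsilane), or the cuprate may add to the lactone methylene. The fallback sets out from 3: TiCl4-promoted Hosomi–Sakurai-type conjugate addition of allenyltributylstannane (SE2' attack, so the propargyl connectivity is fixed and the alkyne is formed free) gives the 4'-(but-3-ynyl) ketone F3. Soft enolisation of F3 with TIPSOTf and Et3N, which removes the more substituted α-hydrogen from the O-silylated oxocarbenium ion, comes back at 8, and step 4 is then not needed.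

**Step 13.** Facial selectivity at C2 may be poor because the unprimed half is still flexible and C5 exerts little bias, or the acid-labile C6 enol ether may be lost under the Lewis acid. The fallback sets out from 22 and closes ring D only after ring C:
- selective cleavage of the TBS enol ether (HF·pyridine, −20 °C; the TIPS enol ether is slower) gives diketone F4;
- Luche reduction reduces C6 and C2, and lactonisation gives lactone allylic alcohol F5;
- MnO2 restores the C2 enone in F6;
- the TiCl4 aldol is then run on this rigid trans-lactone to give F7;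
- NaBH4/CeCl3 reduction of the C3' ketone of F7 comes back at 26.

**Step 15.** Hydride may be delivered to the α face of C6, anti to the side chain, giving the 6β-alkoxide that closes to the cis lactone. The fallback turns that preference to use and sets out from 24: mild hydrolysis of the methyl ester (Me3SnOH, ClCH2CH2Cl) gives keto acid F8. Reduction of F8 with NaBH4 in basic methanol gives the 6β-hydroxy carboxylate F9, which does not lactonise as its salt. Mitsunobu lactonisation (PPh3, diisopropyl azodicarboxylate) closes ring C with inversion at C6 and comes back at 26.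

**Step 17.** Conversion of the lactone into its silyl ketene acetal may be incomplete (C-silylation, or reaction of the ketone only), so that only C4 is aminomethylated. The fallback sets out from 26, where no ketone is present. Lactone enolisation with LiHMDS (excess, −78 °C) and trapping with Me2N=CH2 I gives amine F10. MeI then aqueous NaHCO3 gives the methylene lactone F11, 1 M HCl gives α-ketol F12, and direct methylenation of the single ketone with i-Pr2NH·CF3CO2H and paraformaldehyde in THF comes back at 31.

## Further compounds

F1 | step 12 | C2 propargylic alcohol of 21 (one C2 epimer, set by the reduction catalyst) | COC(=O)CC1(CC1)/C(O[Si](C)(C)C(C)(C)C)=C/CC(OC)(OC)C(O)C#CCCC2=C(O[Si](C(C)C)(C(C)C)C(C)C)C[C@H]3C(=C)CC[C@H]4C(=C)C(=O)O[C@@H]4[C@@H]23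
F2 | step 12 | (5+2) adduct as its C2 allylic alcohol | C1C(OC)(OC)C(O)C3=C(CCC(CC(=O)OC)=C(O[Si](C)(C)C(C)(C)C)[C@@H]13)CCC1=C(O[Si](C(C)C)(C(C)C)C(C)C)C[C@H]2C(=C)CC[C@H]3C(=C)C(=O)O[C@@H]3[C@@H]12
F3 | step 3 | 4'-(but-3-ynyl)-11(13),10(14)-guaiadien-3'-one-12,6-olide (C4' epimers) | C#CCCC1C(=O)C[C@H]2C(=C)CC[C@H]3C(=C)C(=O)O[C@@H]3[C@@H]12
F4 | step 13 | C2,C6-diketone from 22 with the C3' O-TIPS enol ether retained | C1C(OC)(OC)C(=O)C3=C(CC[C@@H](CC(=O)OC)C(=O)[C@@H]13)CCC1=C(O[Si](C(C)C)(C(C)C)C(C)C)C[C@H]2C(=C)CC[C@H]3C(=C)C(=O)O[C@@H]3[C@@H]12
F5 | step 13 | ring C trans-lactone with C2 allylic alcohol and C3' O-TIPS enol ether | C1C(OC)(OC)C(O)C3=C(CC[C@H]4CC(=O)O[C@@H]4[C@@H]13)CCC1=C(O[Si](C(C)C)(C(C)C)C(C)C)C[C@H]2C(=C)CC[C@H]3C(=C)C(=O)O[C@@H]3[C@@H]12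
F6 | step 13 | ring C trans-lactone with C2 enone and C3' O-TIPS enol ether | C1C(OC)(OC)C(=O)C3=C(CC[C@H]4CC(=O)O[C@@H]4[C@@H]13)CCC1=C(O[Si](C(C)C)(C(C)C)C(C)C)C[C@H]2C(=C)CC[C@H]3C(=C)C(=O)O[C@@H]3[C@@H]12
F7 | step 13 | ring D aldol product with ring C lactone closed and C3' ketone | C1C(OC)(OC)[C@]2(O)C3=C(CC[C@H]4CC(=O)O[C@@H]4[C@@H]13)CC[C@]21C(=O)C[C@H]2C(=C)CC[C@H]3C(=C)C(=O)O[C@@H]3[C@H]21
F8 | step 15 | C12 carboxylic acid of ketone 24 | C1C(OC)(OC)[C@]2(O)C3=C(CC[C@@H](CC(=O)O)C(=O)[C@@H]13)CC[C@]21C(=O)C[C@H]2C(=C)CC[C@H]3C(=C)C(=O)O[C@@H]3[C@H]21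
F9 | step 15 | 6β-hydroxy C12 acid with C3' carbinol | C1C(OC)(OC)[C@]2(O)C3=C(CC[C@@H](CC(=O)O)[C@@H](O)[C@@H]13)CC[C@]21C(O)C[C@H]2C(=C)CC[C@H]3C(=C)C(=O)O[C@@H]3[C@H]21
F10 | step 17 | 26 bearing a dimethylaminomethyl group on C11 | C1C(OC)(OC)[C@]2(O)C3=C(CC[C@H]4C(CN(C)C)C(=O)O[C@@H]4[C@@H]13)CC[C@]21C(O)C[C@H]2C(=C)CC[C@H]3C(=C)C(=O)O[C@@H]3[C@H]21
F11 | step 17 | C3 ketal diol with the unprimed α-methylene lactone in place | C1C(OC)(OC)[C@]2(O)C3=C(CC[C@H]4C(=C)C(=O)O[C@@H]4[C@@H]13)CC[C@]21C(O)C[C@H]2C(=C)CC[C@H]3C(=C)C(=O)O[C@@H]3[C@H]21
F12 | step 17 | α-ketol diol with both α-methylene lactones and C4 H2 | C1C(=O)[C@]2(O)C3=C(CC[C@H]4C(=C)C(=O)O[C@@H]4[C@@H]13)CC[C@]21C(O)C[C@H]2C(=C)CC[C@H]3C(=C)C(=O)O[C@@H]3[C@H]21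
A1 | alternative 1 | ring A/B hydroazulene diester (C2 dioxolane, C6 O-TBS, C7=C8, C14 ester) | C1CC2(OCCO2)C3=C(C(=O)OC)CC=C(CC(=O)OC)[C@H](O[Si](C)(C)C(C)(C)C)[C@@H]13
A2 | alternative 1 | methyl 2-diazo-2-(1,4-dioxaspiro[4.4]non-6-en-6-yl)acetate | COC(=O)C(=[N+]=[N-])C1=CCCC12OCCO2
A3 | alternative 1 | methyl (Z)-3-[(tert-butyldimethylsilyl)oxymethylidene]pent-4-enoate | C=C/C(CC(=O)OC)=C\O[Si](C)(C)C(C)(C)C
A4 | alternative 2 | ring A ketol (C15 O-TBS, both lactones as 11-methyl forms) | [C@H]1(CO[Si](C)(C)C(C)(C)C)C(=O)[C@]2(O)C3=C(CC[C@H]4[C@H](C)C(=O)O[C@@H]4[C@@H]13)CC[C@]21C(=O)C[C@H]2C(=C)CC[C@H]3[C@H](C)C(=O)O[C@@H]3[C@H]21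
A5 | alternative 3 | 10'-oxo (14'-nor) target 2-O-TBS ether | C=C1C(=O)[C@]2(O[Si](C)(C)C(C)(C)C)C3=C(CC[C@H]4C(=C)C(=O)O[C@@H]4[C@@H]13)CC[C@]21C(=O)C[C@H]2C(=O)CC[C@H]3C(=C)C(=O)O[C@@H]3[C@H]21
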